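**Plan**
- Retrosynthesis: the dienyl terminus C13–C16 is cut back to the C12 carbonyl of a 12,8-lactone. The C6–C7 bond and the lactone C8–O bond are then cut together, then C9–C10, then C5–C6 and the C4 methyl on a 2-methylcyclohexanone core.
- Enabling feature: O6 and O8 are 1,3-related across C7, and O8 is cis to the C11–C12 arm on C9. A C6 aldehyde, a C7=C8 isopropenyl group on C9 and a C12 acid, all carried by ring A, can therefore close ring B and a cis γ-lactone in one operation.
- Forward: ring A with quaternary C4 is made first; an Ireland–Claisen rearrangement joins C9 to C10; a temporary δ-lactone delivers the seco aldehyde acid; the Prins/lactonisation closes ring B and the γ-lactone; C12 is then grown into the side chain.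
- Stereochemistry: C4 from asymmetric phase-transfer methylation; C9 and C10 from the chair Ireland–Claisen transition state; C5 from hydroboration anti to the two axial methyl groups; C6 and C8 in the key step.

Key step: step 15

Remark (numbering): labdane numbering is used throughout (C17 on C8, C20 on C10); the oxygen-bearing carbon on C4 is called C19 and the C4 methyl C18, with no biogenetic meaning implied.
Remark (step 2): the sense of induction of the phase-transfer methylation cannot be predicted with certainty; the catalyst enantiomer is to be the one that delivers the (S)-ester, both antipodes being equally available.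
Remark (building block): 4,4-dimethoxybutanoic acid is taken as purchasable; it is otherwise one saponification from its commercial methyl ester.

Step 1
Reactants: 1 2-methylcyclohexanone; 2 dimethyl carbonate
Product: 3 methyl 3-methyl-2-oxocyclohexane-1-carboxylate (stereoisomer and enol mixture)
Conditions: NaH (2.2 equiv), THF, reflux; aq. HCl
Reagents that add atoms: none
Why: Claisen-type C-acylation of the ketone enolate goes to the unsubstituted α-carbon, because only that β-keto ester is drained off as its stabilised enolate.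

Step 2
Reactants: 3 methyl 3-methyl-2-oxocyclohexane-1-carboxylate
Product: 4 methyl (1S)-1,3-dimethyl-2-oxocyclohexane-1-carboxylate (both C3 epimers)
Conditions: MeI, CsOH·H2O, homochiral N-spiro bis(binaphthyl) ammonium bromide with 3,4,5-trifluorophenyl groups (1 mol%, of the enantiomeric series that gives the (1S)-ester), toluene, −40 °C
Reagents that add atoms: iodomethane, SMILES CI
Why: asymmetric phase-transfer alkylation, in which the chiral ammonium cation shields one face of the β-keto ester enolate in the ion pair and so should set quaternary C4 as S (the C10 epimers converge in step 3).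

Step 3
Reactants: 4 methyl (1S)-1,3-dimethyl-2-oxocyclohexane-1-carboxylate
Product: 5 methyl (1S)-1,3-dimethyl-2-{[(trifluoromethyl)sulfonyl]oxy}cyclohex-2-ene-1-carboxylate
Conditions: KN(SiMe3)2, THF, −78 °C; PhNTf2, −78 → 0 °C
Reagents that add atoms: N-phenylbis(trifluoromethanesulfonimide), SMILES O=S(=O)(N(c1ccccc1)S(=O)(=O)C(F)(F)F)C(F)(F)F
Why: enol triflate formation is regiospecific because only C10 still carries an α-hydrogen, giving the tetrasubstituted C5=C10 olefin.

Step 4
Reactants: 5 methyl (1S)-1,3-dimethyl-2-{[(trifluoromethyl)sulfonyl]oxy}cyclohex-2-ene-1-carboxylate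
Product: 6 methyl (1S)-2-(hydroxymethyl)-1,3-dimethylcyclohex-2-ene-1-carboxylate
Conditions: Bu3SnCH2OH, Pd(PPh3)4 (5 mol%), LiCl (3 equiv), 1,4-dioxane, 90 °C; used crude
Reagents that add atoms: (tributylstannyl)methanol, SMILES CCCC[Sn](CCCC)(CCCC)CO
Why: Stille cross-coupling of the enol triflate with the hydroxymethyl stannane under zerovalent palladium (chloride displacing triflate on palladium) should install C6 as the allylic alcohol and leave the ester alone.

Step 5
Reactants: 6 methyl (1S)-2-(hydroxymethyl)-1,3-dimethylcyclohex-2-ene-1-carboxylate; 7 4,4-dimethoxybutanoic acid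
Product: 8 methyl (1S)-2-{[(4,4-dimethoxybutanoyl)oxy]methyl}-1,3-dimethylcyclohex-2-ene-1-carboxylate
Conditions: EDC·HCl, DMAP (cat.), CH2Cl2, 0 °C → rt
Reagents that add atoms: none
Why: Steglich-type carbodiimide esterification of the primary allylic alcohol is fast and removes the free γ-hydroxy ester before it can lactonise.

Step 6
Reactants: 8 methyl (1S)-2-{[(4,4-dimethoxybutanoyl)oxy]methyl}-1,3-dimethylcyclohex-2-ene-1-carboxylate
Product: 11 (2R)-4,4-dimethoxy-2-[(1S,3S)-3-(methoxycarbonyl)-1,3-dimethyl-2-methylidenecyclohexyl]butanoic acid, via silyl ketene acetal 9 (not isolated), via trimethylsilyl ester 10 (not isolated)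
Conditions: LiN(i-Pr)2, THF, −78 °C; Me3SiCl/Et3N, −78 °C → rt, then 60 °C; aq. NaOH/MeOH, then pH 5
Reagents that add atoms: none
Why: Ireland–Claisen rearrangement: kinetic deprotonation in THF gives the E(O)-enolate and hence ketene acetal 9 with its side chain cis to the allylic oxygen, the chair transition state puts that chain axial so that C9 and C10 are set together, and the new bond should form on the ring face syn to the planar C4 ester rather than syn to the bulkier C4 methyl, since the C4 group on that face is 1,3-syn-axial to the incoming carbon.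

Step 7
Reactants: 11 (2R)-4,4-dimethoxy-2-[(1S,3S)-3-(methoxycarbonyl)-1,3-dimethyl-2-methylidenecyclohexyl]butanoic acid
Product: 12 (2R)-2-[(1S,3S)-3-(hydroxymethyl)-1,3-dimethyl-2-methylidenecyclohexyl]-4,4-dimethoxybutanoic acid
Conditions: LiBEt3H (4 equiv), THF, 0 °C → rt; aq. citric acid (pH 5)
Reagents that add atoms: none
Why: hydride reduction of the neopentyl methyl ester is chemoselective because the acid is protected in the flask as its lithium carboxylate.

Step 8
Reactants: 12 (2R)-2-[(1S,3S)-3-(hydroxymethyl)-1,3-dimethyl-2-methylidenecyclohexyl]-4,4-dimethoxybutanoic acid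
Product: 14 (2R)-2-[(1S,3S)-3-({[tert-butyl(dimethyl)silyl]oxy}methyl)-1,3-dimethyl-2-methylidenecyclohexyl]-4,4-dimethoxybutanoic acid, via bis-silyl derivative 13 (not isolated)
Conditions: t-BuMe2SiCl (2.5 equiv), imidazole, DMF, rt; then K2CO3, MeOH/H2O; pH 5
Reagents that add atoms: tert-butyl(chloro)dimethylsilane, SMILES CC(C)(C)[Si](C)(C)Cl
Why: silyl ether protection of the C19 alcohol, the silyl ester formed alongside being cleaved by mild methanolysis.

Step 9
Reactants: 14 (2R)-2-[(1S,3S)-3-({[tert-butyl(dimethyl)silyl]oxy}methyl)-1,3-dimethyl-2-methylidenecyclohexyl]-4,4-dimethoxybutanoic acid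
Product: 17 (4R,4aR,8S,8aS)-8-({[tert-butyl(dimethyl)silyl]oxy}methyl)-4-(2,2-dimethoxyethyl)-4a,8-dimethyl-1,4,4a,5,6,7,8,8a-octahydro-3H-isochromen-3-one (trans-fused δ-lactone; labdane locants 4S,5S,9R,10R), via B-alkyl-9-BBN adduct 15 (not isolated), via hydroxy acid 16 (not isolated)
Conditions: 9-BBN (3 equiv), THF, 65 °C; NaOH, H2O2, 0 °C; pH 5; then EDC·HCl, DMAP, CH2Cl2, rt
Reagents that add atoms: hydrogen peroxide, SMILES OO
Why: hydroboration–oxidation followed by carbodiimide lactonisation: with the branched C9 arm and C19 equatorial and both methyl groups axial, the borane should add to the exocyclic C5=C6 olefin from the face away from the two flanking axial methyls, which places H5 cis to the C9 arm (C5 S) and lets the δ-lactone close trans-fused.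

Step 10
Reactants: 17 trans-fused δ-lactone
Product: 18 (3R)-3-[(1R,2S,3S)-3-({[tert-butyl(dimethyl)silyl]oxy}methyl)-2-(hydroxymethyl)-1,3-dimethylcyclohexyl]-5,5-dimethoxypentan-2-one (in equilibrium with its hemiketal)
Conditions: MeLi (1.2 equiv), THF, −78 °C; aq. NH4Cl
Reagents that add atoms: methyllithium, SMILES [Li]C
Why: organolithium mono-addition to a lactone stops at the lithium hemiketal at low temperature, which on work-up gives the C8 methyl ketone (C17 added) and frees the C6 alcohol.

Step 11
Reactants: 18 hydroxy methyl ketone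
Product: 19 [(1S,2S,6S)-2-({[tert-butyl(dimethyl)silyl]oxy}methyl)-6-[(3S)-5,5-dimethoxy-2-methylpent-1-en-3-yl]-2,6-dimethylcyclohexyl]methanol
Conditions: Ph3PCH3Br, KOt-Bu (3 equiv each), THF, 0 → 50 °C
Reagents that add atoms: methyl(triphenyl)phosphonium bromide, SMILES C[P+](c1ccccc1)(c1ccccc1)c1ccccc1.[Br-]
Why: Wittig methylenation of the methyl ketone builds the isopropenyl group (C7=C8), and the hindered C9–H next to quaternary C10 should resist enolisation by the ylide.

Step 12
Reactants: 19 isopropenyl alcohol acetal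
Product: 20 (3S)-3-[(1S,2S,3S)-3-({[tert-butyl(dimethyl)silyl]oxy}methyl)-2-(hydroxymethyl)-1,3-dimethylcyclohexyl]-4-methylpent-4-enal
Conditions: PPTS (cat.), acetone/H2O, 45 °C
Reagents that add atoms: water, SMILES O
Why: mild acid-catalysed acetal hydrolysis unmasks C12 as the aldehyde without touching the neopentyl silyl ether or the olefin.

Step 13
Reactants: 20 hydroxy aldehyde
Product: 21 (3S)-3-[(1S,2S,3S)-3-({[tert-butyl(dimethyl)silyl]oxy}methyl)-2-(hydroxymethyl)-1,3-dimethylcyclohexyl]-4-methylpent-4-enoic acid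
Conditions: NaClO2, NaH2PO4, 2-methylbut-2-ene, t-BuOH/H2O, 0 °C → rt
Reagents that add atoms: sodium chlorite, SMILES [Na+].[O-]Cl=O
Why: Pinnick oxidation converts only the aldehyde into the C12 acid, the scavenger olefin protecting the isopropenyl group and the primary C6 alcohol staying untouched.

Step 14
Reactants: 21 hydroxy acid
Product: 22 (3S)-3-[(1S,2S,3S)-3-({[tert-butyl(dimethyl)silyl]oxy}methyl)-2-formyl-1,3-dimethylcyclohexyl]-4-methylpent-4-enoic acid
Conditions: Dess–Martin periodinane, NaHCO3, CH2Cl2, 0 °C → rt; used at once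
Reagents that add atoms: none
Why: Dess–Martin oxidation gives the C6 aldehyde under near-neutral conditions that should not epimerise C5.

Step 15
Reactants: 22 seco aldehyde acid
Product: 23 (4S,5S,6R,8S,9R,10R)-19-{[tert-butyl(dimethyl)silyl]oxy}-6-hydroxy-13,14,15,16-tetranorlabdan-12,8-olide
Conditions: SnCl4 (1.5 equiv), 2,6-di-tert-butyl-4-methylpyridine (0.3 equiv), CH2Cl2, −78 → −40 °C; aq. NaHCO3
Reagents that add atoms: none
Why: SnCl4 binds the C6 aldehyde oxygen, the terminal carbon C7 of the isopropenyl group attacks C6 through a chair that becomes ring B, and the tertiary C8 cation so formed is captured by the C12 carboxyl oxygen. The closest known reactions are Lewis-acid Prins and carbonyl-ene cyclisations of olefinic aldehydes of the citronellal-to-isopulegol kind and the interception of tertiary cations by carboxylic acids as γ-lactones. Ring B closes 6-endo with respect to the olefin (C7 and C8 both become ring atoms), and the lactone closes as a five-membered ring by exo attack of the carboxyl oxygen on cationic C8. C6 (R) is set by the chair, the tin-bound oxygen going equatorial because the axial position is 1,3-syn-axial to both the C10 and the C4 methyl groups; C8 (S) is set by the C9 arm, which is axial on the new ring and reaches C8 only from its own face, so the lactone is cis-fused and the C8 methyl axial. The step needs cation capture to outrun proton loss and chloride capture, which the pre-positioned intramolecular acid secures, and it needs the aldehyde rather than the olefin to be activated first, which the hindered base secures by removing adventitious HCl.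

Step 16
Reactants: 23 hydroxy lactone
Product: 24 (4S,5S,6R,8S,9R,10R)-19-{[tert-butyl(dimethyl)silyl]oxy}-8,12-epoxy-13,14,15,16-tetranorlabdane-6,12-diol (lactol, both C12 epimers)
Conditions: i-Bu2AlH (2.5 equiv), CH2Cl2, −78 °C; aq. potassium sodium tartrate KNaC4H4O6
Reagents that add atoms: none
Why: half-reduction of the γ-lactone by i-Bu2AlH stops at the lactol, which keeps C12 at the aldehyde level with O8 masked, whereas a 12-halide or sulfonate of the open triol would be displaced by the cis C8 oxygen to give the 8,12-ether.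

Step 17
Reactants: 24 lactol
Product: 26 (4S,5S,6R,8S,9R,10R)-19-{[tert-butyl(dimethyl)silyl]oxy}-8,13-epoxy-14,15,16-trinorlabdane-6,13-diol (six-membered lactol, both C13 epimers), via enol ether 25 (not isolated)
Conditions: Ph3P(CH2OMe)Cl, KN(SiMe3)2 (4 equiv each), THF, 0 °C → rt; then 1 M HCl, THF, rt
Reagents that add atoms: (methoxymethyl)triphenylphosphonium chloride, SMILES COC[P+](c1ccccc1)(c1ccccc1)c1ccccc1.[Cl-]; water, SMILES O
Why: Wittig one-carbon homologation of the lactol with the methoxymethylene ylide and hydrolysis of the enol ether add C13 as an aldehyde, which rests as the six-membered lactol on O8.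

Step 18
Reactants: 26 six-membered lactol
Product: 27 (4S,5S,6R,8S,9R,10R)-19-{[tert-butyl(dimethyl)silyl]oxy}-15,16-dinorlabd-13-yne-6,8-diol
Conditions: dimethyl (1-diazo-2-oxopropyl)phosphonate, K2CO3, MeOH, rt → 40 °C
Reagents that add atoms: dimethyl (1-diazo-2-oxopropyl)phosphonate, SMILES COP(=O)(OC)C(=[N+]=[N-])C(C)=O
Why: Seyferth–Gilbert homologation with the Ohira–Bestmann reagent converts the masked aldehyde into the terminal alkyne C13≡C14 under mildly basic conditions that tolerate both free alcohols.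

Step 19
Reactants: 27 alkyne diol
Product: 28 (4S,5S,6R,8S,9R,10R)-19-{[tert-butyl(dimethyl)silyl]oxy}labda-13(16),14-diene-6,8-diol
Conditions: ethylene (1 atm), second-generation Grubbs catalyst RuCl2(=CHPh)(PCy3)(H2IMes) (5 mol%), CH2Cl2, rt → 40 °C
Reagents that add atoms: ethylene, SMILES C=C
Why: enyne cross-metathesis of the terminal alkyne with ethylene gives the 2-substituted buta-1,3-diene directly (C16 and C15 from ethylene), with no other olefin in the substrate to interfere.

Step 20
Reactants: 28 diene diol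
Product: 29 (4S,5S,6R,8S,9R,10R)-6-acetoxy-19-{[tert-butyl(dimethyl)silyl]oxy}labda-13(16),14-dien-8-ol
Conditions: Ac2O, pyridine, DMAP (cat.), CH2Cl2, 0 °C → rt
Reagents that add atoms: acetic anhydride, SMILES CC(=O)OC(C)=O
Why: DMAP-catalysed acetylation takes the secondary equatorial C6 alcohol, while the tertiary C8 alcohol is not acylated under these conditions and C19 is still silylated.

Step 21
Reactants: 29 silyl ether acetate
Product: 30 (4S,5S,6R,8S,9R,10R)-6-acetoxylabda-13(16),14-diene-8,19-diol (target)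
Conditions: HF·pyridine, pyridine/THF, 0 °C → rt
Reagents that add atoms: none
Why: fluoride desilylation under buffered acidic conditions frees the C19 alcohol without base-induced acetyl migration from O6 to the nearby O19 and without harming the diene.

**Compound list**
1 | 2-methylcyclohexanone | CC1CCCCC1=O | starting material
2 | dimethyl carbonate | COC(=O)OC | starting material
3 | methyl 3-methyl-2-oxocyclohexane-1-carboxylate | COC(=O)C1CCCC(C)C1=O | intermediate
4 | methyl (1S)-1,3-dimethyl-2-oxocyclohexane-1-carboxylate | COC(=O)[C@@]1(C)CCCC(C)C1=O | intermediate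
5 | methyl (1S)-1,3-dimethyl-2-{[(trifluoromethyl)sulfonyl]oxy}cyclohex-2-ene-1-carboxylate | COC(=O)[C@@]1(C)CCCC(C)=C1OS(=O)(=O)C(F)(F)F | intermediate
6 | methyl (1S)-2-(hydroxymethyl)-1,3-dimethylcyclohex-2-ene-1-carboxylate | COC(=O)[C@@]1(C)CCCC(C)=C1CO | intermediate
7 | 4,4-dimethoxybutanoic acid | COC(OC)CCC(O)=O | starting material
8 | methyl (1S)-2-{[(4,4-dimethoxybutanoyl)oxy]methyl}-1,3-dimethylcyclohex-2-ene-1-carboxylate | COC(=O)[C@@]1(C)CCCC(C)=C1COC(=O)CCC(OC)OC | intermediate
9 | trimethylsilyl ketene acetal of 8 (side chain cis to the allylic oxygen) | COC(OC)C/C=C(/O[Si](C)(C)C)OCC1=C(C)CCC[C@]1(C)C(=O)OC | intermediate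
10 | trimethylsilyl ester of 11 | COC(OC)C[C@@H](C(=O)O[Si](C)(C)C)[C@]1(C)CCC[C@](C)(C(=O)OC)C1=C | intermediate
11 | (2R)-4,4-dimethoxy-2-[(1S,3S)-3-(methoxycarbonyl)-1,3-dimethyl-2-methylidenecyclohexyl]butanoic acid | COC(OC)C[C@@H](C(O)=O)[C@]1(C)CCC[C@](C)(C(=O)OC)C1=C | intermediate
12 | (2R)-2-[(1S,3S)-3-(hydroxymethyl)-1,3-dimethyl-2-methylidenecyclohexyl]-4,4-dimethoxybutanoic acid | COC(OC)C[C@@H](C(O)=O)[C@]1(C)CCC[C@](C)(CO)C1=C | intermediate
13 | tert-butyldimethylsilyl ester of 14 | COC(OC)C[C@@H](C(=O)O[Si](C)(C)C(C)(C)C)[C@]1(C)CCC[C@](C)(CO[Si](C)(C)C(C)(C)C)C1=C | intermediate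
14 | (2R)-2-[(1S,3S)-3-({[tert-butyl(dimethyl)silyl]oxy}methyl)-1,3-dimethyl-2-methylidenecyclohexyl]-4,4-dimethoxybutanoic acid | COC(OC)C[C@@H](C(O)=O)[C@]1(C)CCC[C@](C)(CO[Si](C)(C)C(C)(C)C)C1=C | intermediate
15 | C6-(9-borabicyclo[3.3.1]nonan-9-yl) adduct of 14, acid as its acyloxyborane | COC(OC)C[C@@H](C(=O)OB1C2CCCC1CCC2)[C@]1(C)CCC[C@](C)(CO[Si](C)(C)C(C)(C)C)[C@H]1CB1C2CCCC1CCC2 | intermediate
16 | (2R)-2-[(1R,2S,3S)-3-({[tert-butyl(dimethyl)silyl]oxy}methyl)-2-(hydroxymethyl)-1,3-dimethylcyclohexyl]-4,4-dimethoxybutanoic acid | COC(OC)C[C@@H](C(O)=O)[C@]1(C)CCC[C@](C)(CO[Si](C)(C)C(C)(C)C)[C@H]1CO | intermediate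
17 | (4R,4aR,8S,8aS)-8-({[tert-butyl(dimethyl)silyl]oxy}methyl)-4-(2,2-dimethoxyethyl)-4a,8-dimethyl-1,4,4a,5,6,7,8,8a-octahydro-3H-isochromen-3-one | COC(OC)C[C@@H]1[C@]2(C)CCC[C@](C)(CO[Si](C)(C)C(C)(C)C)[C@H]2COC1=O | intermediate
18 | (3R)-3-[(1R,2S,3S)-3-({[tert-butyl(dimethyl)silyl]oxy}methyl)-2-(hydroxymethyl)-1,3-dimethylcyclohexyl]-5,5-dimethoxypentan-2-one | COC(OC)C[C@@H](C(C)=O)[C@]1(C)CCC[C@](C)(CO[Si](C)(C)C(C)(C)C)[C@H]1CO | intermediate
19 | [(1S,2S,6S)-2-({[tert-butyl(dimethyl)silyl]oxy}methyl)-6-[(3S)-5,5-dimethoxy-2-methylpent-1-en-3-yl]-2,6-dimethylcyclohexyl]methanol | COC(OC)C[C@@H](C(C)=C)[C@]1(C)CCC[C@](C)(CO[Si](C)(C)C(C)(C)C)[C@H]1CO | intermediate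
20 | (3S)-3-[(1S,2S,3S)-3-({[tert-butyl(dimethyl)silyl]oxy}methyl)-2-(hydroxymethyl)-1,3-dimethylcyclohexyl]-4-methylpent-4-enal | O=CC[C@@H](C(C)=C)[C@]1(C)CCC[C@](C)(CO[Si](C)(C)C(C)(C)C)[C@H]1CO | intermediate
21 | (3S)-3-[(1S,2S,3S)-3-({[tert-butyl(dimethyl)silyl]oxy}methyl)-2-(hydroxymethyl)-1,3-dimethylcyclohexyl]-4-methylpent-4-enoic acid | OC(=O)C[C@@H](C(C)=C)[C@]1(C)CCC[C@](C)(CO[Si](C)(C)C(C)(C)C)[C@H]1CO | intermediate
22 | (3S)-3-[(1S,2S,3S)-3-({[tert-butyl(dimethyl)silyl]oxy}methyl)-2-formyl-1,3-dimethylcyclohexyl]-4-methylpent-4-enoic acid | OC(=O)C[C@@H](C(C)=C)[C@]1(C)CCC[C@](C)(CO[Si](C)(C)C(C)(C)C)[C@H]1C=O | intermediate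
23 | (4S,5S,6R,8S,9R,10R)-19-{[tert-butyl(dimethyl)silyl]oxy}-6-hydroxy-13,14,15,16-tetranorlabdan-12,8-olide | O=C3C[C@@H]1[C@]2(C)CCC[C@](C)(CO[Si](C)(C)C(C)(C)C)[C@H]2[C@H](O)C[C@]1(C)O3 | intermediate
24 | (4S,5S,6R,8S,9R,10R)-19-{[tert-butyl(dimethyl)silyl]oxy}-8,12-epoxy-13,14,15,16-tetranorlabdane-6,12-diol | OC3C[C@@H]1[C@]2(C)CCC[C@](C)(CO[Si](C)(C)C(C)(C)C)[C@H]2[C@H](O)C[C@]1(C)O3 | intermediate
25 | (4S,5S,6R,8S,9R,10R)-19-{[tert-butyl(dimethyl)silyl]oxy}-13-methoxy-14,15,16-trinorlabd-12-ene-6,8-diol (E/Z) | COC=CC[C@@H]1[C@]2(C)CCC[C@](C)(CO[Si](C)(C)C(C)(C)C)[C@H]2[C@H](O)C[C@]1(C)O | intermediate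
26 | (4S,5S,6R,8S,9R,10R)-19-{[tert-butyl(dimethyl)silyl]oxy}-8,13-epoxy-14,15,16-trinorlabdane-6,13-diol | OC3CC[C@@H]1[C@]2(C)CCC[C@](C)(CO[Si](C)(C)C(C)(C)C)[C@H]2[C@H](O)C[C@]1(C)O3 | intermediate
27 | (4S,5S,6R,8S,9R,10R)-19-{[tert-butyl(dimethyl)silyl]oxy}-15,16-dinorlabd-13-yne-6,8-diol | C#CCC[C@@H]1[C@]2(C)CCC[C@](C)(CO[Si](C)(C)C(C)(C)C)[C@H]2[C@H](O)C[C@]1(C)O | intermediate
28 | (4S,5S,6R,8S,9R,10R)-19-{[tert-butyl(dimethyl)silyl]oxy}labda-13(16),14-diene-6,8-diol | C=CC(=C)CC[C@@H]1[C@]2(C)CCC[C@](C)(CO[Si](C)(C)C(C)(C)C)[C@H]2[C@H](O)C[C@]1(C)O | intermediate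
29 | (4S,5S,6R,8S,9R,10R)-6-acetoxy-19-{[tert-butyl(dimethyl)silyl]oxy}labda-13(16),14-dien-8-ol | C=CC(=C)CC[C@@H]1[C@]2(C)CCC[C@](C)(CO[Si](C)(C)C(C)(C)C)[C@H]2[C@H](OC(C)=O)C[C@]1(C)O | intermediate
30 | (4S,5S,6R,8S,9R,10R)-6-acetoxylabda-13(16),14-diene-8,19-diol | C=CC(=C)CC[C@@H]1[C@]2(C)CCC[C@](C)(CO)[C@H]2[C@H](OC(C)=O)C[C@]1(C)O | target

**Count and risks**
Total step count: 21. Longest linear sequence: 21 steps (from 1).

Most likely to fail, in this order:

Step 6. What may go wrong is loss of facial control at C10 (bond formation syn to the C4 methyl instead of syn to the C4 ester), together with leakage through the Z(O)-enolate or a boat-like transition state; none of this can be repaired later. The size difference between ester and methyl is modest, so this is the weakest stereochemical link. The fallback replaces substrate control by reagent control and sets out from 8. Enolisation with the (S,S)-configured chiral bromoborane 2-bromo-4,5-diphenyl-1,3-bis{[3,5-bis(trifluoromethyl)phenyl]sulfonyl}-1,3,2-diazaborolidine (assumed to be the matched enantiomer) and Et3N in toluene/hexane at −78 °C should give the boron ketene acetal F3. On warming to −20 °C the chair [3,3] shift is then steered by the C2-symmetric ligand rather than by C4 and should give the acyloxyborane F4, which aqueous work-up hydrolyses to 11, where the route is rejoined.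

Step 15. What may go wrong is proton loss from the C8 cation (carbonyl-ene outcome), direct protonation of the isopropenyl group by adventitious HCl with lactonisation but no C6–C7 bond, or partial loss of the silyl ether.

Step 2. What may go wrong is weak enantiofacial discrimination in the ion-pair methylation, since the electrophile is small and the ester is a methyl ester. The fallback uses a covalent auxiliary and sets out from 3. Condensation with tert-butyl D-valinate (cat. acid, toluene, water removal) should give the enamino ester F1. Deprotonation with lithium diisopropylamide in toluene with HMPA and methylation with MeI should give the α-methylated imine F2, in which the valine stereocentre has directed the electrophile. Aqueous citric acid then hydrolyses F2 to 4 and releases the amino ester for reuse.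

**Further compounds**
F1 | step 2 | methyl 2-{[(2R)-1-tert-butoxy-3-methyl-1-oxobutan-2-yl]amino}-3-methylcyclohex-1-ene-1-carboxylate | COC(=O)C1=C(N[C@H](C(C)C)C(=O)OC(C)(C)C)C(C)CCC1
F2 | step 2 | methyl (1S)-2-{[(2R)-1-tert-butoxy-3-methyl-1-oxobutan-2-yl]imino}-1,3-dimethylcyclohexane-1-carboxylate | COC(=O)[C@@]1(C)CCCC(C)C1=N[C@H](C(C)C)C(=O)OC(C)(C)C
F3 | step 6 | boron ketene acetal of 8 with the (4S,5S)-4,5-diphenyl-1,3-bis{[3,5-bis(trifluoromethyl)phenyl]sulfonyl}-1,3,2-diazaborolidin-2-yl group on oxygen | COC(OC)C/C=C(/OB1N(S(=O)(=O)c2cc(cc(c2)C(F)(F)F)C(F)(F)F)[C@@H](c2ccccc2)[C@H](c2ccccc2)N1S(=O)(=O)c1cc(cc(c1)C(F)(F)F)C(F)(F)F)OCC1=C(C)CCC[C@]1(C)C(=O)OC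
F4 | step 6 | acyloxyborane of 11 with the same diazaborolidinyl group | COC(OC)C[C@@H](C(=O)OB1N(S(=O)(=O)c2cc(cc(c2)C(F)(F)F)C(F)(F)F)[C@@H](c2ccccc2)[C@H](c2ccccc2)N1S(=O)(=O)c1cc(cc(c1)C(F)(F)F)C(F)(F)F)[C@]1(C)CCC[C@](C)(C(=O)OC)C1=C
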